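**Retrosynthetic overview**

- The target ⇐ its hexa-O-methyl ether ⇐ a tetra-aryl pinacol. Each exocyclic C=C comes from 1,4-loss of MeOH from a (3-methoxybenzofuran-2-yl)carbinol, so the central C–C single bond of the diene is the pinacol bond.
- Pinacol ⇐ two molecules of a 2-aroyl-3-methoxybenzofuran by reductive homocoupling. A titanium ketyl (a polarity-reversed, acyl-anion-like carbonyl carbon) bonds to the carbonyl carbon of a second molecule, so two normally electrophilic carbons are joined.
- Aroylbenzofuran ⇐ methyl 4-methoxysalicylate + 3,4-dimethoxyphenacyl bromide (O-alkylation, Dieckmann closure, O-methylation in one flask).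
- Ring order: the furan ring of each benzofuran half is the only ring made (step 1). The central C–C bond follows (step 2), and the two Z-alkenes and the free phenols come last (step 3).

Assumption: the target has no stereocentre and is achiral, so "single enantiomer" is read as the single (2Z,2'Z) alkene isomer in the SMILES (ring oxygen syn to the central bond, catechol ring syn to C3=O, on both halves).

**Route**

Step 1
Reactants: 1 methyl 2-hydroxy-4-methoxybenzoate; 2 2-bromo-1-(3,4-dimethoxyphenyl)ethan-1-one
Product: 5 (3,6-dimethoxy-1-benzofuran-2-yl)(3,4-dimethoxyphenyl)methanone, via phenacyl ether 3 (not isolated), via 2-aroyl-3-hydroxybenzofuran 4 (not isolated)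
Conditions: Cs2CO3 (3 equiv), DMF, 25 °C then 80 °C; then Me2SO4 (1.3 equiv), 25 °C
Reagents that add atoms: dimethyl sulfate, COS(=O)(=O)OC
Why: Williamson etherification of the phenol with the phenacyl bromide is followed by a Dieckmann-type intramolecular Claisen condensation of the doubly activated OCH2C(=O)Ar methylene onto the ester, and the resulting cesium 2-aroylbenzofuran-3-olate is methylated on oxygen by the hard electrophile because O-alkylation keeps the benzofuran aromatic; no stereocentre is formed.

Step 2
Reactants: 5 (3,6-dimethoxy-1-benzofuran-2-yl)(3,4-dimethoxyphenyl)methanone (two molecules)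
Product: 6 1,2-bis(3,6-dimethoxy-1-benzofuran-2-yl)-1,2-bis(3,4-dimethoxyphenyl)ethane-1,2-diol (meso/rac mixture)
Conditions: TiCl4 (2 equiv), Zn dust (4 equiv), pyridine (1 equiv), THF, reflux 1 h; then 5, −10 to 0 °C; 10% aq K2CO3 (product kept base-washed, Et3N-deactivated silica)
Reagents that add atoms: none
Why: Mukaiyama–Corey low-valent titanium pinacol coupling: single-electron transfer turns the normally electrophilic carbonyl carbon of 5 into a titanium-bound ketyl (a polarity-reversed, acyl-anion-like d1 carbon) that bonds to the carbonyl carbon of a second molecule on the titanium template, with pyridine and 0 °C stopping the reaction at the pinacolate before deoxygenation; the two new carbinol centres form as a meso/rac mixture, which is immaterial because both become sp2 in step 3.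

Step 3
Reactants: 6 1,2-bis(3,6-dimethoxy-1-benzofuran-2-yl)-1,2-bis(3,4-dimethoxyphenyl)ethane-1,2-diol
Product: 8 (2Z,2'Z)-2,2'-[1,2-bis(3,4-dihydroxyphenyl)ethane-1,2-diylidene]bis(6-hydroxy-1-benzofuran-3(2H)-one), via its hexa-O-methyl derivative 7 (not isolated)
Conditions: BBr3 (14 equiv), CH2Cl2, −78 °C (1 h) to 25 °C (12 h); then H2O, 0 °C
Reagents that add atoms: none
Why: Proposed new method: BBr3 turns each tertiary, doubly benzylic carbinol into a borate leaving group that ionises at −78 °C to a cation fully delocalised onto the 3-methoxy oxygen (an O-methylated aurone, too stabilised for a pinacol-type 1,2-shift), bromide removes that methyl by SN2 to unveil the C3 ketone and the exocyclic alkene, and allylic 1,3-strain against the 3-OMe group in the ionising rotamer places the bulkier quaternary (second time: tetrasubstituted vinyl) carbon syn to the ring oxygen and the aryl syn to C3, which is the Z geometry at both alkenes, after which warming effects ordinary BBr3 cleavage of the six aryl methyl ethers while acid-mediated E/Z equilibration of the free 4'-hydroxyaurone units (through quinone-methide tautomers) backs up the same, expected thermodynamic Z,Z isomer; the closest known reactions are the acid dehydration of 3-oxybenzofuran-2-yl carbinols (aurone aldol adducts) to aurones and the BBr3 demethylation of aurone methyl ethers.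

**Compound list**

1 | methyl 2-hydroxy-4-methoxybenzoate | COC(=O)c1ccc(OC)cc1O | starting material
2 | 2-bromo-1-(3,4-dimethoxyphenyl)ethan-1-one | COc1ccc(C(=O)CBr)cc1OC | starting material
3 | methyl 2-[2-(3,4-dimethoxyphenyl)-2-oxoethoxy]-4-methoxybenzoate (phenacyl ether) | COC(=O)c1ccc(OC)cc1OCC(=O)c1ccc(OC)c(OC)c1 | intermediate (not isolated)
4 | (3,4-dimethoxyphenyl)(3-hydroxy-6-methoxy-1-benzofuran-2-yl)methanone (present in the flask as its cesium enolate) | COc1ccc2c(O)c(C(=O)c3ccc(OC)c(OC)c3)oc2c1 | intermediate (not isolated)
5 | (3,6-dimethoxy-1-benzofuran-2-yl)(3,4-dimethoxyphenyl)methanone | COc1ccc2c(OC)c(C(=O)c3ccc(OC)c(OC)c3)oc2c1 | intermediate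
6 | 1,2-bis(3,6-dimethoxy-1-benzofuran-2-yl)-1,2-bis(3,4-dimethoxyphenyl)ethane-1,2-diol (meso/rac mixture, no descriptor given; both centres are destroyed in step 3) | COc1ccc2c(OC)c(C(O)(c3ccc(OC)c(OC)c3)C(O)(c3ccc(OC)c(OC)c3)c3oc4cc(OC)ccc4c3OC)oc2c1 | intermediate
7 | (2Z,2'Z)-2,2'-[1,2-bis(3,4-dimethoxyphenyl)ethane-1,2-diylidene]bis(6-methoxy-1-benzofuran-3(2H)-one) | O=C1/C(=C(/C(=C2\Oc3cc(OC)ccc3C2=O)c2ccc(OC)c(OC)c2)c2ccc(OC)c(OC)c2)Oc2cc(OC)ccc21 | intermediate (not isolated)
8 | (2Z,2'Z)-2,2'-[1,2-bis(3,4-dihydroxyphenyl)ethane-1,2-diylidene]bis(6-hydroxy-1-benzofuran-3(2H)-one) | O=C1/C(=C(/C(=C2\Oc3cc(O)ccc3C2=O)c2ccc(O)c(O)c2)c2ccc(O)c(O)c2)Oc2cc(O)ccc21 | target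

**Totals**

Total step count: 3. Longest linear sequence: 3 (the route is linear; step 2 is a homodimerisation).

**Steps most likely to fail, with fallbacks**

Step 2 (reductive homocoupling) is the riskiest. The titanium pinacolate of this very electron-rich diaryl ketone may ionise or be over-reduced on the Lewis-acidic metal, or the diol may be too labile to isolate. The fallback drives deoxygenation to completion and restores the oxidation level afterwards. It sets out from 5: TiCl4/Zn in refluxing THF (full McMurry olefination) gives 1,2-bis(3,6-dimethoxy-1-benzofuran-2-yl)-1,2-bis(3,4-dimethoxyphenyl)ethene F1 (E/Z mixture, immaterial because this bond becomes the single bond). Two-electron oxidative demethylation of its 1,6-dimethoxytriene with (NH4)2Ce(NO3)6 in MeCN/H2O at 0 °C, the reaction that turns 1,4-dimethoxyarenes into quinones, then gives 7 with loss of two MeOH. The route is rejoined at 7, which is demethylated with BBr3 as in the second half of step 3.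

Step 3 (tandem ionisation/demethylation) comes next. The risks are a 1,2-aryl shift of the pinacol, incomplete ether cleavage, or an E-configured alkene. The fallback uncouples the two events and replaces the Lewis-acid ionisation by protic solvolysis. It sets out from 6: TsOH·H2O (10 mol %) in wet acetone at 0–25 °C hydrolyses the enol ethers and dehydrates, giving isolated 7 with loss of methanol. The geometry of 7 can be checked (NOE, X-ray) and, if an E-alkene is present, equilibrated with catalytic I2 in CHCl3 in daylight. Clean 7 then undergoes the ether cleavage alone (BBr3, CH2Cl2, −78 to 25 °C), returning to the route at 8. No compound outside the list is made (F0).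

Step 1 (one-flask alkylation/Dieckmann/O-methylation) is the third. The risks are a stalled Dieckmann closure or C-methylation of the ambident enolate. The fallback brings the aroyl group in last by a Weinreb ketone synthesis. It sets out from 1 and returns at 5:
- Methyl bromoacetate/K2CO3 in acetone gives methyl 4-methoxy-2-(2-methoxy-2-oxoethoxy)benzoate F2.
- NaOMe in MeOH/toluene closes it to methyl 3-hydroxy-6-methoxy-1-benzofuran-2-carboxylate F3.
- Me2SO4/K2CO3 in acetone gives methyl 3,6-dimethoxy-1-benzofuran-2-carboxylate F4; O-methylation of such 3-hydroxy esters is dependable.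
- Me(MeO)NH·HCl/i-PrMgCl in THF at −20 °C gives N,3,6-trimethoxy-N-methyl-1-benzofuran-2-carboxamide F5.
- (3,4-Dimethoxyphenyl)magnesium bromide in THF at 0 °C converts F5 into 5.

**Further compounds**

F1 | step 2 | 1,2-bis(3,6-dimethoxy-1-benzofuran-2-yl)-1,2-bis(3,4-dimethoxyphenyl)ethene (E/Z mixture, no descriptor given) | COc1ccc2c(OC)c(C(=C(c3ccc(OC)c(OC)c3)c3oc4cc(OC)ccc4c3OC)c3ccc(OC)c(OC)c3)oc2c1
F0 | step 3 | none | none
F2 | step 1 | methyl 4-methoxy-2-(2-methoxy-2-oxoethoxy)benzoate | COC(=O)COc1cc(OC)ccc1C(=O)OC
F3 | step 1 | methyl 3-hydroxy-6-methoxy-1-benzofuran-2-carboxylate | COC(=O)c1oc2cc(OC)ccc2c1O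
F4 | step 1 | methyl 3,6-dimethoxy-1-benzofuran-2-carboxylate | COC(=O)c1oc2cc(OC)ccc2c1OC
F5 | step 1 | N,3,6-trimethoxy-N-methyl-1-benzofuran-2-carboxamide | CON(C)C(=O)c1oc2cc(OC)ccc2c1OC
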